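**Assumption:** the target has no stereocentre and is achiral, so no enantiomer has to be controlled. Compound 1 is used as the racemate because its stereocentre becomes sp2 in the pyrone.

**Retrosynthetic overview**
- The 2-OMe group is cut last. The α-methoxy-γ-pyrone comes from a 4-hydroxy-2-pyrone by methylation of the lactone carbonyl oxygen.
- The acetate comes from chemoselective esterification of the primary alcohol while the acidic pyrone 4-OH is present.
- The pyrone is the only ring. It is closed by lactonisation of an acyclic 3,5-dioxo methyl ester, forming the ring O–C2 bond.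
- The C5–C6 bond comes from γ-acylation of the dianion of methyl 2-methyl-3-oxopentanoate with 12-dodecanolide. The lactone supplies C6, the whole C11 chain and the terminal oxygen without a protecting group.

**Step 1**
Reactants: 1 methyl 2-methyl-3-oxopentanoate (racemic); 2 oxacyclotridecan-2-one (12-dodecanolide)
Product: 4 methyl 16-hydroxy-2,4-dimethyl-3,5-dioxohexadecanoate, via dilithium dianion 3 (not isolated)
Conditions: 1 (2.2 equiv), LiN(iPr)2 (LDA, 4.5 equiv), THF, 0 °C, 45 min; then 2 (1.0 equiv), −78 °C → rt; 1 M HCl quench
Reagents that add atoms: none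
Why: In this Huckin–Weiler-type Claisen acylation the more basic γ-carbanion of the β-keto ester dianion attacks the lactone carbonyl and opens the ring to the alkoxide, excess dianion deprotonates the new 1,3-diketone so no second addition occurs, and the two epimerisable stereocentres of 4 do not matter because both become sp2 in step 2.

**Step 2**
Reactants: 4 methyl 16-hydroxy-2,4-dimethyl-3,5-dioxohexadecanoate
Product: 5 4-hydroxy-6-(11-hydroxyundecyl)-3,5-dimethyl-2H-pyran-2-one
Conditions: DBU (2 equiv), toluene, 80 °C, 12 h; then 1 M HCl wash
Reagents that add atoms: none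
Why: DBU enolises the C5 ketone and the enol oxygen attacks the methyl ester (lactonisation by intramolecular transesterification, loss of MeOH), driven by formation of the conjugated, acidic 4-hydroxy-2-pyrone, and any ester exchange with the free primary alcohol still ends in the same pyrone.

**Step 3**
Reactants: 5 4-hydroxy-6-(11-hydroxyundecyl)-3,5-dimethyl-2H-pyran-2-one
Product: 6 11-(4-hydroxy-3,5-dimethyl-2-oxo-2H-pyran-6-yl)undecyl acetate
Conditions: AcOH (solvent), p-toluenesulfonic acid monohydrate (p-MeC6H4SO3H·H2O, 5 mol %), 70 °C, 4 h
Reagents that add atoms: acetic acid, CC(=O)O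
Why: Fischer esterification is under thermodynamic control, so only the aliphatic primary alcohol is acetylated, because the vinylogous-acid 4-OH would give an anhydride-like enol acetate that does not persist in acidic AcOH.

**Step 4**
Reactants: 6 11-(4-hydroxy-3,5-dimethyl-2-oxo-2H-pyran-6-yl)undecyl acetate
Product: 8 11-(6-methoxy-3,5-dimethyl-4-oxo-4H-pyran-2-yl)undecyl acetate, via hydroxypyrylium triflate 7 (not isolated)
Conditions: MeOTf (1.5 equiv), CH2Cl2, 0 °C → rt, 16 h; then sat. aq. NaHCO3
Reagents that add atoms: methyl trifluoromethanesulfonate (MeOTf), COS(=O)(=O)C(F)(F)F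
Why: In this base-free O-methylation of the neutral tautomer (Beak-type regiospecific alkylation) the only nucleophilic oxygen is the lactone carbonyl, so the 2-methoxy-4-hydroxypyrylium salt 7 forms, its charge shields it from a second methylation, it loses the 4-OH proton on NaHCO3 work-up to give the α-methoxy-γ-pyrone, and the acetate is inert.

**Compound list**
1 | methyl 2-methyl-3-oxopentanoate (racemic) | CCC(=O)C(C)C(=O)OC | starting material
2 | oxacyclotridecan-2-one (12-dodecanolide) | O=C1CCCCCCCCCCCO1 | starting material
3 | dilithium bis-enolate (dianion) of 1 | [Li+].[Li+].CC=C([O-])C(C)=C([O-])OC | intermediate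
4 | methyl 16-hydroxy-2,4-dimethyl-3,5-dioxohexadecanoate (diastereomer and enol mixture) | COC(=O)C(C)C(=O)C(C)C(=O)CCCCCCCCCCCO | intermediate
5 | 4-hydroxy-6-(11-hydroxyundecyl)-3,5-dimethyl-2H-pyran-2-one | O=c1oc(CCCCCCCCCCCO)c(C)c(O)c1C | intermediate
6 | 11-(4-hydroxy-3,5-dimethyl-2-oxo-2H-pyran-6-yl)undecyl acetate | CC(=O)OCCCCCCCCCCCc1oc(=O)c(C)c(O)c1C | intermediate
7 | 2-(11-acetoxyundecyl)-4-hydroxy-6-methoxy-3,5-dimethylpyrylium triflate | COc1[o+]c(CCCCCCCCCCCOC(C)=O)c(C)c(O)c1C.[O-]S(=O)(=O)C(F)(F)F | intermediate
8 | 11-(6-methoxy-3,5-dimethyl-4-oxo-4H-pyran-2-yl)undecyl acetate (CNP0129758.0, achiral) | COc1oc(CCCCCCCCCCCOC(C)=O)c(C)c(=O)c1C | target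

**Total step count:** 4. **Longest linear sequence:** 4.

**Steps most likely to fail, with fallbacks**

Step 1 carries the most risk. A secondary γ-carbanion may enolise the unactivated lactone instead of acylating, which would give low yields. The fallback forms the C–C bond by aldol addition and oxidation instead of acylation, and it carries the acetate from the start.
- It sets out from 2, together with dianion 3 made from 1 as before, and comes back to the route at 6, bypassing steps 2 and 3.
- Lactone 2 is half-reduced with iBu2AlH (1.0 equiv, CH2Cl2, −78 °C) to 12-hydroxydodecanal F1.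
- This is acetylated (Ac2O, pyridine) to 12-oxododecyl acetate F2.
- Dianion 3 (1.1 equiv, THF, −78 °C) adds to the aldehyde much faster than to the acetate. It gives methyl 16-acetoxy-5-hydroxy-2,4-dimethyl-3-oxohexadecanoate F3 as a diastereomer mixture, which is of no consequence.
- Dess–Martin periodinane in CH2Cl2 oxidises the carbinol to methyl 16-acetoxy-2,4-dimethyl-3,5-dioxohexadecanoate F4.
- DBU in toluene at 80 °C closes the ring directly to 6.

Step 4 is second. Possible problems are incomplete conversion, imperfect regiocontrol, or difficult purification of the ester-bearing product. The fallback drops the late, neutral-tautomer alkylation. It methylates the pyronate anion before the ester is installed, so the last step becomes a simple acetylation.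
- It sets out from 5 and comes back at 8.
- Diol 5 is heated with Me2SO4 and CaCO3 in acetone at reflux. Only the acidic pyrone OH is deprotonated and alkylated, and the neutral primary alcohol does not react.
- The product is 2-(11-hydroxyundecyl)-6-methoxy-3,5-dimethyl-4H-pyran-4-one F6. Chromatography frees this polar free alcohol from any regioisomer.
- Ac2O and pyridine in CH2Cl2 then give 8.

Step 3 is third. The equilibrium acetylation may be incomplete, or the pyrone may erode in hot acid. The fallback replaces selective mono-acylation by exhaustive acylation followed by selective deacylation.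
- It sets out from 5 and comes back at 6.
- Diol 5 is treated with Ac2O (3 equiv), pyridine and DMAP (cat.) to give 11-(4-acetoxy-3,5-dimethyl-2-oxo-2H-pyran-6-yl)undecyl acetate F5. O-to-C acyl migration is not possible because C3 carries a methyl group.
- Stirring F5 in MeOH with NaHCO3 at rt, followed by acidification, cleaves only the activated, anhydride-like enol acetate. The primary acetate stays and 6 is obtained.

**Further compounds**
F1 | step 1 | 12-hydroxydodecanal | O=CCCCCCCCCCCCO
F2 | step 1 | 12-oxododecyl acetate | CC(=O)OCCCCCCCCCCCC=O
F3 | step 1 | methyl 16-acetoxy-5-hydroxy-2,4-dimethyl-3-oxohexadecanoate (diastereomer mixture) | COC(=O)C(C)C(=O)C(C)C(O)CCCCCCCCCCCOC(C)=O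
F4 | step 1 | methyl 16-acetoxy-2,4-dimethyl-3,5-dioxohexadecanoate | COC(=O)C(C)C(=O)C(C)C(=O)CCCCCCCCCCCOC(C)=O
F5 | step 3 | 11-(4-acetoxy-3,5-dimethyl-2-oxo-2H-pyran-6-yl)undecyl acetate | CC(=O)OCCCCCCCCCCCc1oc(=O)c(C)c(OC(C)=O)c1C
F6 | step 4 | 2-(11-hydroxyundecyl)-6-methoxy-3,5-dimethyl-4H-pyran-4-one | COc1oc(CCCCCCCCCCCO)c(C)c(=O)c1C
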